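**Analysis of the target**

The target 21 is a (2S)-flavanone. Ring A (C4a to C8a) carries phenols at C5 and C7, ring C is the chroman-4-one ring O1–C2–C3–C4, and ring B is a 4'-hydroxyphenyl group on C2. Ring B bears at C3' an (E)-7-hydroxy-3,7-dimethyloct-2-enyl chain, which is a geranyl group hydrated at its far end. C2 is the only stereocentre. It is benzylic, bound to O1 and β to the C4 ketone, so an enolate at C3 can expel the ring A phenoxide (retro-oxa-Michael) and re-close, which erases it. The other delicate sites are the three phenols, the tertiary carbinol, and the trisubstituted alkene ortho to the 4'-phenol, where acid can drive cyclisation to a chroman. The difficulty is therefore the order of events more than the skeleton: C2 must be set with absolute control, ring C closed and the C4 ketone revealed without base, and all protecting groups removed under mild, weakly acidic conditions. The strategy rests on the C3–C4 bond of ring C. C4 is the acyl carbon of a ring A aryl ketone and C3 is the carbon next to C2, so an enol ether of an ortho-acetyl group and a vinyl group on C2 are the two halves of a metathesis that forms C3=C4. The C2–O1 bond is made beforehand as an enantioenriched allylic aryl ether.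

**Retrosynthetic reasoning**

21 to 20. The last operation is planned first. Target 21 is traced to the 4-silyloxy-2H-chromene 20, in which C4 is masked as a silyl enol ether and every hydroxyl carries a silyl group. Only O–Si bonds are cut, so one acidic fluoride treatment protonates C3, gives the ketone and frees five hydroxyls without base. Silyl groups are chosen throughout because acetal removal would need acid strong enough to cyclise the side chain, and hydrogenolysis would reduce its alkene.

20 to 19. Ring C is opened at C3=C4. Cutting here, and not at O1–C2 or C2–C3, keeps C2 out of the ring-forming event. It turns the two ring carbons into two alkenes of 19: the vinyl group on C2 and the silyl enol ether of the ring A acetyl group. The forward reaction is a ruthenium-carbene ring-closing metathesis that must pick this pair out of three alkenes and deliver C4 at the ketone oxidation level in masked form.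

19 to 18. The enol O–Si bond is cut to give methyl ketone 18. The acetyl group has only one enolisable position, so the forward soft enolisation has no regiochemical question. It must only leave the ionisable allylic aryl ether alone.

18 to 14 and 16. The C2–O1 bond is cut, and this is the one place where the stereocentre is made. The cut gives the ring A phenol 16 as nucleophile and the ring B cinnamyl carbonate 14 as electrophile. This pair suits an iridium-catalysed allylic etherification, which has to give the branched regioisomer and the S configuration in one step. Phenol 16 comes from 15 by silylating two of its three hydroxyls; the hydroxyl that stays free is the one held by the hydrogen bond to the acetyl group, which is the one needed.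

14 to 12 to 11. These are functional group changes only: the carbonate is made from allylic alcohol 12, and 12 from cinnamate 11 by 1,2-reduction. A tert-butyl carbonate is chosen because its leaving group ends as a hindered alkoxide that does not attack aryl silyl ethers in the etherification.

11 to 10 and 6. The bond between C3' of ring B and C1 of the side chain is cut to aryl boronate 10 and allylic bromide 6. This joins two fragments of similar size, and an allyl–palladium coupling places the aryl group at the primary terminus and keeps the (E) alkene. Boron is used and not lithium because an aryllithium ortho to a silyloxy group would suffer O-to-C silyl migration. Boronate 10 goes back through bromide 9 and aldehyde 8 to 7.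

6 to 1. The side chain is traced through alcohol 5 and acetate 4 to hydroxy acetate 3 and to 1. The C7–O bond comes from Markovnikov hydration of the remote alkene of 1, which is the more electron-rich of the two. The acetate keeps the two ends of the chain distinct until the carbinol is capped.

**Alternatives that were turned down**

Alternative 1: Here C2–C3 is disconnected, and ring C arises by a Petasis–Ferrier rearrangement of the enol acetal 2-[3-bromo-4-(silyloxy)phenyl]-4-methylene-1,3-benzodioxine A2. A chiral acid ionises the C2–O3 bond and the liberated enol carbon recombines with the oxocarbenium carbon to give the (2S)-3'-bromo-tris(silyloxy)flavanone A1.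
- For: the C2–C3 bond and the stereocentre are made in one catalytic, ring-forming step from a racemic acetal, and the bromide allows late attachment of the side chain.
- Against: the stereo-determining event is recombination of an ion pair whose cation is stabilised by a para-silyloxyaryl group, so it is long-lived and loosely held by the chiral counter-ion. The acid that triggers it can also re-open the product and strip aryl silyl ethers. The side chain must then be coupled onto a finished flavanone under basic cross-coupling conditions, where C2 is at risk.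
- Comparison: on convergence of the core and on setting C2 during ring closure this alternative is stronger. The chosen route offers instead a stereocentre set by a well-understood catalyst class before the ring exists, a stereochemically silent ring closure, and no base after ring C is formed.

Alternative 2: Here ring A is built last by cutting C7–C8. The (S)-dihydropyranone keto ester A4 carries a 6-methyl group and a malonyl-type side chain. Its vinylogous enolate attacks the ester carbonyl; loss of the ester alkoxide and enolisation give the (2S)-5,7-dihydroxyflavanone A3 with silyl groups only on the 4'-oxygen and the carbinol.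
- For: ring A needs no protecting groups, aromatisation is a strong driving force, and C2 can be set early on a dihydropyranone by established asymmetric methods.
- Against: A4 has three acidic sites. The 1,3-dicarbonyl methylene is deprotonated first, which deactivates the ester, so a polyanion is required. That strongly basic medium acts on a β-aryl-β-oxy enone that can open by retro-oxa-Michael and lose C2. Building A4 is also long.
- Comparison: it is stronger on protecting-group economy for ring A. The chosen route spends one silylation on a commercial ring A ketone, removes everything in one final step, and is shorter and safer for C2.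

Alternative 3: Here O1–C8a is disconnected. In the syn-1,3-diol A6, the C2 hydroxyl displaces an ortho-bromide on ring A in an Ullmann-type etherification under copper catalysis, giving the (2S,4R)-flavan-4-ol A5. Oxidation at C4 and removal of three allyl ethers follow.
- For: the C2–O bond is not broken, so C2 cannot scramble in the ring closure, and the C4 hydroxyl cannot compete because it would form a four-membered ring.
- Against: the aryl bromide carries two alkoxy donors and is slow to react, which calls for heat and strong base. Two stereocentres must be made to keep one. The C4 alcohol must be oxidised afterwards, and allyl ethers (needed because silyl ethers would not survive the coupling base) require a separate transition-metal deallylation.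
- Comparison: the ring closure itself is probably more certain than a metathesis at a hindered enol ether. The chosen route offers in its place the correct oxidation level at C4 directly from the ring closure, one stereocentre only, and a single global deprotection.

Key step: step 14

Assumption (remark on the chemistry): the phosphoramidite ligand L of (Sa,Sc,Sc) configuration, O,O'-(1,1'-binaphthyl-2,2'-diyl) N,N-bis(1-phenylethyl)phosphoramidite, is taken to give the (S)-ether with cinnamyl carbonates. If a first run shows the opposite sense, the (Ra,Rc,Rc) ligand is used and nothing else changes.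

**Route**

Step 1
Reactants: 1 geranyl acetate [(E)-3,7-dimethylocta-2,6-dien-1-yl acetate]
Product: 3 (E)-7-hydroxy-3,7-dimethyloct-2-en-1-yl acetate, via organomercurial acetate 2 (not isolated)
Conditions: Hg(OAc)2 (1.0 equiv), THF/H2O 1:1, rt; then NaBH4, 3 M aq NaOH, 0 °C, short contact
Reagents that add atoms: water, O
Why: Oxymercuration–demercuration; the remote trisubstituted alkene is the more nucleophilic because the 2,3-alkene is deactivated by the allylic acetate, water adds at the tertiary carbon (Markovnikov), and cold, brief borohydride reduction removes mercury while sparing the acetate; no stereocentre remains.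

Step 2
Reactants: 3 (E)-7-hydroxy-3,7-dimethyloct-2-en-1-yl acetate
Product: 4 (E)-3,7-dimethyl-7-(triethylsilyloxy)oct-2-en-1-yl acetate
Conditions: TESOTf, 2,6-lutidine, CH2Cl2, −78 → 0 °C
Reagents that add atoms: triethylsilyl trifluoromethanesulfonate, CC[Si](CC)(CC)OS(=O)(=O)C(F)(F)F
Why: Silylation of a tertiary alcohol with a silyl triflate and a hindered base; the carbinol is capped before the allylic position is activated, so it cannot close onto C3 to form a tetrahydropyran, and the triethylsilyl group is chosen for easy removal by acidic fluoride at the end.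

Step 3
Reactants: 4 (E)-3,7-dimethyl-7-(triethylsilyloxy)oct-2-en-1-yl acetate
Product: 5 (E)-3,7-dimethyl-7-(triethylsilyloxy)oct-2-en-1-ol
Conditions: K2CO3 (0.2 equiv), MeOH, 0 °C → rt
Reagents that add atoms: none
Why: Base-catalysed transesterification (methanolysis) of a primary allylic acetate; a tertiary triethylsilyl ether is inert under these conditions.

Step 4
Reactants: 5 (E)-3,7-dimethyl-7-(triethylsilyloxy)oct-2-en-1-ol
Product: 6 triethyl{[(E)-8-bromo-2,6-dimethyloct-6-en-2-yl]oxy}silane
Conditions: CBr4, PPh3, CH2Cl2, −20 → 0 °C
Reagents that add atoms: carbon tetrabromide, BrC(Br)(Br)Br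
Why: Appel bromination; bromide displaces the alkoxyphosphonium at the primary allylic carbon without allylic transposition, so the (E) alkene is kept, and the neutral medium spares the silyl ether.

Step 5
Reactants: 7 3-bromo-4-hydroxybenzaldehyde
Product: 8 3-bromo-4-(tert-butyldimethylsilyloxy)benzaldehyde
Conditions: TBSCl, imidazole, CH2Cl2, rt
Reagents that add atoms: tert-butyldimethylsilyl chloride, CC(C)(C)[Si](C)(C)Cl
Why: Standard phenol silylation; the same silyl group as on ring A is used so that one fluoride treatment removes all of them.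

Step 6
Reactants: 8 3-bromo-4-(tert-butyldimethylsilyloxy)benzaldehyde
Product: 9 ethyl (E)-3-[3-bromo-4-(tert-butyldimethylsilyloxy)phenyl]prop-2-enoate
Conditions: Ph3P=CHCO2Et, toluene, 80 °C
Reagents that add atoms: ethyl (triphenylphosphoranylidene)acetate, CCOC(=O)C=P(c1ccccc1)(c1ccccc1)c1ccccc1
Why: Wittig olefination with a stabilised ylide, which should be strongly (E)-selective with an aryl aldehyde and needs no added base that could attack the aryl silyl ether.

Step 7
Reactants: 9 ethyl (E)-3-[3-bromo-4-(tert-butyldimethylsilyloxy)phenyl]prop-2-enoate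
Product: 10 ethyl (E)-3-[4-(tert-butyldimethylsilyloxy)-3-(4,4,5,5-tetramethyl-1,3,2-dioxaborolan-2-yl)phenyl]prop-2-enoate
Conditions: B2pin2, Pd(dppf)Cl2 (3 mol %), KOAc, 1,4-dioxane, 85 °C
Reagents that add atoms: bis(pinacolato)diboron, CC1(C)OB(B2OC(C)(C)C(C)(C)O2)OC1(C)C
Why: Miyaura borylation; the weak acetate base tolerates the enoate and the aryl silyl ether, and the palladium route avoids an ortho-silyloxy aryllithium, which would undergo O-to-C silyl migration.

Step 8
Reactants: 10 ethyl (E)-3-[4-(tert-butyldimethylsilyloxy)-3-(4,4,5,5-tetramethyl-1,3,2-dioxaborolan-2-yl)phenyl]prop-2-enoate; 6 triethyl{[(E)-8-bromo-2,6-dimethyloct-6-en-2-yl]oxy}silane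
Product: 11 ethyl (E)-3-{4-(tert-butyldimethylsilyloxy)-3-[(E)-3,7-dimethyl-7-(triethylsilyloxy)oct-2-en-1-yl]phenyl}prop-2-enoate
Conditions: Pd(PPh3)4 (5 mol %), K3PO4 (3 equiv), THF/H2O 10:1, 50 °C
Reagents that add atoms: none
Why: Suzuki–Miyaura allyl–aryl coupling; zerovalent palladium ionises the allylic bromide to a π-allyl complex, the aryl group is transferred from boron and reductive elimination occurs at the unhindered primary terminus, giving the linear product; syn–anti exchange at the trisubstituted terminus is slow, so the (E) geometry should be kept.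

Step 9
Reactants: 11 ethyl (E)-3-{4-(tert-butyldimethylsilyloxy)-3-[(E)-3,7-dimethyl-7-(triethylsilyloxy)oct-2-en-1-yl]phenyl}prop-2-enoate
Product: 12 (E)-3-{4-(tert-butyldimethylsilyloxy)-3-[(E)-3,7-dimethyl-7-(triethylsilyloxy)oct-2-en-1-yl]phenyl}prop-2-en-1-ol
Conditions: i-Bu2AlH (2.5 equiv), CH2Cl2, −78 °C
Reagents that add atoms: none
Why: 1,2-Reduction of an α,β-unsaturated ester to the allylic alcohol by i-Bu2AlH at low temperature; silyl ethers and both alkenes are untouched.

Step 10
Reactants: 12 (E)-3-{4-(tert-butyldimethylsilyloxy)-3-[(E)-3,7-dimethyl-7-(triethylsilyloxy)oct-2-en-1-yl]phenyl}prop-2-en-1-ol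
Product: 14 tert-butyl (E)-3-{4-(tert-butyldimethylsilyloxy)-3-[(E)-3,7-dimethyl-7-(triethylsilyloxy)oct-2-en-1-yl]phenyl}prop-2-en-1-yl carbonate, via lithium alkoxide 13 (not isolated)
Conditions: n-BuLi (1.05 equiv), THF, −78 °C; then Boc2O, −78 → 0 °C
Reagents that add atoms: di-tert-butyl dicarbonate, CC(C)(C)OC(=O)OC(=O)OC(C)(C)C
Why: O-Acylation of a lithium alkoxide with Boc2O, the usual way to allylic tert-butyl carbonates; this carbonate is chosen because it resists transesterification by aryloxide and releases only a hindered alkoxide in step 12.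

Step 11
Reactants: 15 2,4,6-trihydroxyacetophenone (dried)
Product: 16 1-[2,4-bis(tert-butyldimethylsilyloxy)-6-hydroxyphenyl]ethan-1-one
Conditions: TBSCl (2.1 equiv), imidazole, DMF, 0 °C → rt
Reagents that add atoms: tert-butyldimethylsilyl chloride, CC(C)(C)[Si](C)(C)Cl
Why: Regioselective phenol silylation; the unchelated 4-hydroxyl reacts first, then one ortho hydroxyl, and the last one stays free because it is held in the hydrogen bond to the acetyl carbonyl.

Step 12
Reactants: 16 1-[2,4-bis(tert-butyldimethylsilyloxy)-6-hydroxyphenyl]ethan-1-one; 14 tert-butyl (E)-3-{4-(tert-butyldimethylsilyloxy)-3-[(E)-3,7-dimethyl-7-(triethylsilyloxy)oct-2-en-1-yl]phenyl}prop-2-en-1-yl carbonate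
Product: 18 1-{2,4-bis(tert-butyldimethylsilyloxy)-6-[((1S)-1-{4-(tert-butyldimethylsilyloxy)-3-[(E)-3,7-dimethyl-7-(triethylsilyloxy)oct-2-en-1-yl]phenyl}prop-2-en-1-yl)oxy]phenyl}ethan-1-one, via lithium aryloxide 17 (not isolated)
Conditions: 16 (1.5 equiv), LiOt-Bu (0.5 equiv), THF, 0 °C; then 14, [Ir(cod)Cl]2 (2 mol %), (Sa,Sc,Sc)-L (4 mol %, pre-activated with n-PrNH2 at 50 °C, volatiles removed), THF, rt
Reagents that add atoms: none
Why: Iridium-catalysed asymmetric allylic etherification of a cinnamyl carbonate with an aryloxide; the cyclometalated iridium phosphoramidite ionises the carbonate, and the aryloxide attacks the aryl-bearing terminus on the face left open by the ligand, giving the branched ether and setting C2 as S. The tert-butoxide released is quenched by excess 16, so the medium stays weakly basic and the silyl ethers are not attacked.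

Step 13
Reactants: 18 1-{2,4-bis(tert-butyldimethylsilyloxy)-6-[((1S)-1-{4-(tert-butyldimethylsilyloxy)-3-[(E)-3,7-dimethyl-7-(triethylsilyloxy)oct-2-en-1-yl]phenyl}prop-2-en-1-yl)oxy]phenyl}ethan-1-one
Product: 19 tert-butyl{[1-(2,4-bis(tert-butyldimethylsilyloxy)-6-{[(1S)-1-{4-(tert-butyldimethylsilyloxy)-3-[(E)-3,7-dimethyl-7-(triethylsilyloxy)oct-2-en-1-yl]phenyl}prop-2-en-1-yl]oxy}phenyl)ethenyl]oxy}dimethylsilane
Conditions: TBSOTf (1.5 equiv), Et3N (3 equiv), CH2Cl2, −78 → 0 °C; chromatography on Et3N-deactivated silica
Reagents that add atoms: tert-butyldimethylsilyl trifluoromethanesulfonate, CC(C)(C)[Si](C)(C)OS(=O)(=O)C(F)(F)F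
Why: Soft enolisation of a methyl ketone with a silyl triflate and an amine gives the only possible silyl enol ether; excess amine and low temperature keep the Lewis acid from ionising the allylic aryl ether, so C2 is untouched.

Step 14
Reactants: 19 tert-butyl{[1-(2,4-bis(tert-butyldimethylsilyloxy)-6-{[(1S)-1-{4-(tert-butyldimethylsilyloxy)-3-[(E)-3,7-dimethyl-7-(triethylsilyloxy)oct-2-en-1-yl]phenyl}prop-2-en-1-yl]oxy}phenyl)ethenyl]oxy}dimethylsilane
Product: 20 (2S)-4,5,7-tris(tert-butyldimethylsilyloxy)-2-{4-(tert-butyldimethylsilyloxy)-3-[(E)-3,7-dimethyl-7-(triethylsilyloxy)oct-2-en-1-yl]phenyl}-2H-chromene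
Conditions: second-generation Grubbs catalyst (H2IMes)(PCy3)Cl2Ru=CHPh (10 mol %), 1,4-benzoquinone (20 mol %), toluene (0.005 M), 50 °C, argon sparge, dark
Reagents that add atoms: none
Why: The ruthenium benzylidene exchanges onto the monosubstituted vinyl group on C2, the only terminal alkene that can load the catalyst, giving an alkylidene held next to the enol ether. A [2+2] cycloaddition with the tethered 1,1-disubstituted silyl enol ether places the fully substituted carbon at the β position of the ruthenacyclobutane, and cycloreversion forms C3=C4 and a ruthenium methylidene that leaves as ethylene on the next turnover. The closest known reactions are ring-closing metathesis of silyl enol ethers to cyclic silyl enol ethers, notably the closure of N-allyl ortho-(1-silyloxyvinyl)anilines to 4-silyloxy-1,2-dihydroquinolines, and of allyl ortho-vinylphenyl ethers to 2H-chromenes. Ring C is closed as a six-membered oxacycle with an endocyclic C3=C4 alkene, a closure favoured by the ortho arrangement on ring A and driven by loss of ethylene at high dilution. No stereocentre is formed; C2 comes from step 12 and is a spectator as long as its allylic hydrogen is not moved. The selectivity needed is chemoselectivity among three alkenes, and substitution secures it: the vinyl group initiates, the enol ether can react only intramolecularly, and the trisubstituted side-chain alkene is hindered and would give a macrocycle. 1,4-Benzoquinone intercepts ruthenium hydrides that would migrate the vinyl double bond toward C2, and the moderate temperature with exclusion of light guards against reversible oxa-6π opening of the 2H-chromene. The peri contact between the silyloxy groups at C4 and C5 is the main cost, which is why the reaction is given time at 50 °C and not pushed hotter.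

Step 15
Reactants: 20 (2S)-4,5,7-tris(tert-butyldimethylsilyloxy)-2-{4-(tert-butyldimethylsilyloxy)-3-[(E)-3,7-dimethyl-7-(triethylsilyloxy)oct-2-en-1-yl]phenyl}-2H-chromene
Product: 21 (2S)-5,7-dihydroxy-2-{4-hydroxy-3-[(E)-7-hydroxy-3,7-dimethyloct-2-en-1-yl]phenyl}chroman-4-one (CNP0161524.1)
Conditions: HF·pyridine, pyridine, THF, 0 °C → rt; quench with Me3SiOMe
Reagents that add atoms: none
Why: Protodesilylation by acidic fluoride; the silyl enol ether is protonated at C3 and gives the C4 ketone, and the same reagent cleaves the three aryl silyl ethers and the tertiary triethylsilyl ether. The pyridine-buffered medium is never basic, so retro-oxa-Michael opening of ring C is not available and C2 stays S.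

**Compound list**

1 | geranyl acetate, (E)-3,7-dimethylocta-2,6-dien-1-yl acetate | CC(C)=CCC/C(C)=C/COC(C)=O | starting material
2 | (E)-6-(acetoxymercurio)-7-hydroxy-3,7-dimethyloct-2-en-1-yl acetate, racemic at C6, not isolated | CC(C)(O)C([Hg]OC(C)=O)CC/C(C)=C/COC(C)=O | intermediate
3 | (E)-7-hydroxy-3,7-dimethyloct-2-en-1-yl acetate | CC(C)(O)CCC/C(C)=C/COC(C)=O | intermediate
4 | (E)-3,7-dimethyl-7-(triethylsilyloxy)oct-2-en-1-yl acetate | CC[Si](CC)(CC)OC(C)(C)CCC/C(C)=C/COC(C)=O | intermediate
5 | (E)-3,7-dimethyl-7-(triethylsilyloxy)oct-2-en-1-ol | CC[Si](CC)(CC)OC(C)(C)CCC/C(C)=C/CO | intermediate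
6 | triethyl{[(E)-8-bromo-2,6-dimethyloct-6-en-2-yl]oxy}silane | CC[Si](CC)(CC)OC(C)(C)CCC/C(C)=C/CBr | intermediate
7 | 3-bromo-4-hydroxybenzaldehyde | O=Cc1ccc(O)c(Br)c1 | starting material
8 | 3-bromo-4-(tert-butyldimethylsilyloxy)benzaldehyde | O=Cc1ccc(O[Si](C)(C)C(C)(C)C)c(Br)c1 | intermediate
9 | ethyl (E)-3-[3-bromo-4-(tert-butyldimethylsilyloxy)phenyl]prop-2-enoate | CCOC(=O)/C=C/c1ccc(O[Si](C)(C)C(C)(C)C)c(Br)c1 | intermediate
10 | ethyl (E)-3-[4-(tert-butyldimethylsilyloxy)-3-(4,4,5,5-tetramethyl-1,3,2-dioxaborolan-2-yl)phenyl]prop-2-enoate | CCOC(=O)/C=C/c1ccc(O[Si](C)(C)C(C)(C)C)c(B2OC(C)(C)C(C)(C)O2)c1 | intermediate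
11 | ethyl (E)-3-{4-(tert-butyldimethylsilyloxy)-3-[(E)-3,7-dimethyl-7-(triethylsilyloxy)oct-2-en-1-yl]phenyl}prop-2-enoate | C/C(=C\Cc1cc(/C=C/C(=O)OCC)ccc1O[Si](C)(C)C(C)(C)C)CCCC(C)(C)O[Si](CC)(CC)CC | intermediate
12 | (E)-3-{4-(tert-butyldimethylsilyloxy)-3-[(E)-3,7-dimethyl-7-(triethylsilyloxy)oct-2-en-1-yl]phenyl}prop-2-en-1-ol | C/C(=C\Cc1cc(/C=C/CO)ccc1O[Si](C)(C)C(C)(C)C)CCCC(C)(C)O[Si](CC)(CC)CC | intermediate
13 | lithium alkoxide of 12, not isolated | C/C(=C\Cc1cc(/C=C/CO[Li])ccc1O[Si](C)(C)C(C)(C)C)CCCC(C)(C)O[Si](CC)(CC)CC | intermediate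
14 | tert-butyl (E)-3-{4-(tert-butyldimethylsilyloxy)-3-[(E)-3,7-dimethyl-7-(triethylsilyloxy)oct-2-en-1-yl]phenyl}prop-2-en-1-yl carbonate | C/C(=C\Cc1cc(/C=C/COC(=O)OC(C)(C)C)ccc1O[Si](C)(C)C(C)(C)C)CCCC(C)(C)O[Si](CC)(CC)CC | intermediate
15 | 2,4,6-trihydroxyacetophenone | CC(=O)c1c(O)cc(O)cc1O | starting material
16 | 1-[2,4-bis(tert-butyldimethylsilyloxy)-6-hydroxyphenyl]ethan-1-one | CC(=O)c1c(O)cc(O[Si](C)(C)C(C)(C)C)cc1O[Si](C)(C)C(C)(C)C | intermediate
17 | lithium aryloxide of 16, not isolated | CC(=O)c1c(O[Li])cc(O[Si](C)(C)C(C)(C)C)cc1O[Si](C)(C)C(C)(C)C | intermediate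
18 | (S)-1-arylallyl aryl ether with ortho acetyl group (name as in step 12) | C/C(=C\Cc1cc([C@@H](Oc2cc(O[Si](C)(C)C(C)(C)C)cc(O[Si](C)(C)C(C)(C)C)c2C(C)=O)C=C)ccc1O[Si](C)(C)C(C)(C)C)CCCC(C)(C)O[Si](CC)(CC)CC | intermediate
19 | (S)-1-arylallyl aryl ether with ortho 1-(tert-butyldimethylsilyloxy)vinyl group (name as in step 13) | C/C(=C\Cc1cc([C@@H](Oc2cc(O[Si](C)(C)C(C)(C)C)cc(O[Si](C)(C)C(C)(C)C)c2C(=C)O[Si](C)(C)C(C)(C)C)C=C)ccc1O[Si](C)(C)C(C)(C)C)CCCC(C)(C)O[Si](CC)(CC)CC | intermediate
20 | (2S)-4,5,7-tris(tert-butyldimethylsilyloxy)-2-{4-(tert-butyldimethylsilyloxy)-3-[(E)-3,7-dimethyl-7-(triethylsilyloxy)oct-2-en-1-yl]phenyl}-2H-chromene | C/C(=C\Cc1cc([C@@H]2C=C(O[Si](C)(C)C(C)(C)C)c3c(O[Si](C)(C)C(C)(C)C)cc(O[Si](C)(C)C(C)(C)C)cc3O2)ccc1O[Si](C)(C)C(C)(C)C)CCCC(C)(C)O[Si](CC)(CC)CC | intermediate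
21 | (2S)-5,7-dihydroxy-2-{4-hydroxy-3-[(E)-7-hydroxy-3,7-dimethyloct-2-en-1-yl]phenyl}chroman-4-one | C/C(=C\Cc1cc([C@@H]2CC(=O)c3c(O)cc(O)cc3O2)ccc1O)CCCC(C)(C)O | target

**Step count and risk**

Total: 15 steps. Longest linear sequence: 11 steps (1 → 3 → 4 → 5 → 6 → 11 → 12 → 14 → 18 → 19 → 20 → 21). The ring B branch from 7 is 10 steps and the ring A branch from 15 is 5 steps.

Least certain steps:

Step 14 (key step).
- What may go wrong: the enol ether carbon is flanked by two ortho oxygen substituents, and the product has peri-related silyloxy groups at C4 and C5. Ring closure may therefore be slow enough for intermolecular coupling through the vinyl groups or catalyst decay to take over. Ruthenium-hydride double-bond migration at the allylic ether would erase C2, and reversible electrocyclic opening of the 2H-chromene on heating or in light would erode its configuration.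
- Fallback: move the C3=C4 closure from a ruthenium enol-ether metathesis to a titanium-alkylidene olefin–ester cyclisation, which ends in an irreversible carbonyl olefination and carries a small methoxy group at C4. It sets out from 14. Commercial methyl 2,4,6-trihydroxybenzoate F1 is silylated as in step 11 to methyl 2-hydroxy-4,6-bis(tert-butyldimethylsilyloxy)benzoate F2. F2 is joined to 14 under the conditions of step 12 to give the (S)-1-arylallyl ether of the methyl benzoate F3. F3 is treated with a Takai–Utimoto-type titanium ethylidene (TiCl4, TMEDA, Zn, PbCl2, CH3CHBr2, THF), which exchanges onto the vinyl group and then olefinates the ester carbonyl to give the (2S)-4-methoxy-2H-chromene F4. HF·pyridine followed by brief dilute aqueous HCl in THF at 0 °C hydrolyses the methyl enol ether and removes the silyl groups, and the route is rejoined at 21.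

Step 12.
- What may go wrong: the aryloxide is chelated by the acetyl group and is a weak nucleophile, and it is also a good leaving group. With the electron-rich ring B the branched ether may be re-ionised by the catalyst, which would erode the enantiomeric purity and shift material to the linear ether. Silyl transfer between aryloxides is a further risk.
- Fallback: separate the stereo-determining step from the aryl ether formation. It sets out from 14, which is converted with the (Ra,Rc,Rc) ligand, [Ir(cod)Cl]2 and KHCO3 as a hydroxide equivalent into (R)-1-{4-(tert-butyldimethylsilyloxy)-3-[(E)-3,7-dimethyl-7-(triethylsilyloxy)oct-2-en-1-yl]phenyl}prop-2-en-1-ol F5. A Mitsunobu reaction of F5 with phenol 16 (PPh3, diisopropyl azodicarboxylate, toluene, −20 °C) inverts the carbinol centre and returns to the route at 18.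

Step 8.
- What may go wrong: cleavage of the aryl silyl ether by the aqueous base, followed by O-allylation of the freed phenoxide; protodeboronation of the hindered ortho-silyloxy boronate; and partial coupling at the tertiary allyl terminus or loss of alkene geometry through the π-allyl complex.
- Fallback: replace the boron partner by tin and run the coupling without base. It sets out from 9, which is stannylated with (Me3Sn)2 and Pd(PPh3)4 in toluene at 100 °C to ethyl (E)-3-[4-(tert-butyldimethylsilyloxy)-3-(trimethylstannyl)phenyl]prop-2-enoate F6. A Stille coupling of F6 with 6 (Pd2(dba)3, AsPh3, THF, 50 °C) returns to the route at 11.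

Step 15.
- What may go wrong: slow cleavage of the 4'-O silyl ether under buffered acidic fluoride would force long exposure. During that time acid-promoted addition of the ortho phenol to the side-chain alkene, or ionisation of the carbinol, can begin. A switch to basic fluoride would instead invite ring opening at C2.
- Fallback: split the unmasking into two events of different type. It sets out from 20. Aqueous AcOH in THF hydrolyses the silyl enol ether and the tertiary triethylsilyl ether to (2S)-5,7-bis(tert-butyldimethylsilyloxy)-2-{4-(tert-butyldimethylsilyloxy)-3-[(E)-7-hydroxy-3,7-dimethyloct-2-en-1-yl]phenyl}chroman-4-one F7. KHF2 in MeOH at rt, a weakly acidic reagent selective for aryl silyl ethers, then frees the three phenols and returns to the route at 21.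

**Further compounds**

F1 | step 14 | methyl 2,4,6-trihydroxybenzoate | COC(=O)c1c(O)cc(O)cc1O
F2 | step 14 | methyl 2-hydroxy-4,6-bis(tert-butyldimethylsilyloxy)benzoate | COC(=O)c1c(O)cc(O[Si](C)(C)C(C)(C)C)cc1O[Si](C)(C)C(C)(C)C
F3 | step 14 | methyl 2,4-bis(tert-butyldimethylsilyloxy)-6-{[(1S)-1-{4-(tert-butyldimethylsilyloxy)-3-[(E)-3,7-dimethyl-7-(triethylsilyloxy)oct-2-en-1-yl]phenyl}prop-2-en-1-yl]oxy}benzoate | C/C(=C\Cc1cc([C@@H](Oc2cc(O[Si](C)(C)C(C)(C)C)cc(O[Si](C)(C)C(C)(C)C)c2C(=O)OC)C=C)ccc1O[Si](C)(C)C(C)(C)C)CCCC(C)(C)O[Si](CC)(CC)CC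
F4 | step 14 | (2S)-5,7-bis(tert-butyldimethylsilyloxy)-2-{4-(tert-butyldimethylsilyloxy)-3-[(E)-3,7-dimethyl-7-(triethylsilyloxy)oct-2-en-1-yl]phenyl}-4-methoxy-2H-chromene | C/C(=C\Cc1cc([C@@H]2C=C(OC)c3c(O[Si](C)(C)C(C)(C)C)cc(O[Si](C)(C)C(C)(C)C)cc3O2)ccc1O[Si](C)(C)C(C)(C)C)CCCC(C)(C)O[Si](CC)(CC)CC
F5 | step 12 | (R)-1-{4-(tert-butyldimethylsilyloxy)-3-[(E)-3,7-dimethyl-7-(triethylsilyloxy)oct-2-en-1-yl]phenyl}prop-2-en-1-ol | C/C(=C\Cc1cc([C@H](O)C=C)ccc1O[Si](C)(C)C(C)(C)C)CCCC(C)(C)O[Si](CC)(CC)CC
F6 | step 8 | ethyl (E)-3-[4-(tert-butyldimethylsilyloxy)-3-(trimethylstannyl)phenyl]prop-2-enoate | CCOC(=O)/C=C/c1ccc(O[Si](C)(C)C(C)(C)C)c([Sn](C)(C)C)c1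
F7 | step 15 | (2S)-5,7-bis(tert-butyldimethylsilyloxy)-2-{4-(tert-butyldimethylsilyloxy)-3-[(E)-7-hydroxy-3,7-dimethyloct-2-en-1-yl]phenyl}chroman-4-one | C/C(=C\Cc1cc([C@@H]2CC(=O)c3c(O[Si](C)(C)C(C)(C)C)cc(O[Si](C)(C)C(C)(C)C)cc3O2)ccc1O[Si](C)(C)C(C)(C)C)CCCC(C)(C)O
A1 | alternative 1 | (2S)-2-[3-bromo-4-(tert-butyldimethylsilyloxy)phenyl]-5,7-bis(tert-butyldimethylsilyloxy)chroman-4-one | Brc1cc([C@@H]2CC(=O)c3c(O[Si](C)(C)C(C)(C)C)cc(O[Si](C)(C)C(C)(C)C)cc3O2)ccc1O[Si](C)(C)C(C)(C)C
A2 | alternative 1 | 2-[3-bromo-4-(tert-butyldimethylsilyloxy)phenyl]-5,7-bis(tert-butyldimethylsilyloxy)-4-methylene-4H-1,3-benzodioxine | C=C1OC(c2ccc(O[Si](C)(C)C(C)(C)C)c(Br)c2)Oc2cc(O[Si](C)(C)C(C)(C)C)cc(O[Si](C)(C)C(C)(C)C)c21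
A3 | alternative 2 | (2S)-5,7-dihydroxy-2-{3-[(E)-3,7-dimethyl-7-(triethylsilyloxy)oct-2-en-1-yl]-4-(triisopropylsilyloxy)phenyl}chroman-4-one | C/C(=C\Cc1cc([C@@H]2CC(=O)c3c(O)cc(O)cc3O2)ccc1O[Si](C(C)C)(C(C)C)C(C)C)CCCC(C)(C)O[Si](CC)(CC)CC
A4 | alternative 2 | methyl 3-[(2S)-2-{3-[(E)-3,7-dimethyl-7-(triethylsilyloxy)oct-2-en-1-yl]-4-(triisopropylsilyloxy)phenyl}-6-methyl-4-oxo-3,4-dihydro-2H-pyran-5-yl]-3-oxopropanoate | C/C(=C\Cc1cc([C@@H]2CC(=O)C(C(=O)CC(=O)OC)=C(C)O2)ccc1O[Si](C(C)C)(C(C)C)C(C)C)CCCC(C)(C)O[Si](CC)(CC)CC
A5 | alternative 3 | (2S,4R)-5,7-bis(allyloxy)-2-{4-(allyloxy)-3-[(E)-3,7-dimethyl-7-(triethylsilyloxy)oct-2-en-1-yl]phenyl}chroman-4-ol | C/C(=C\Cc1cc([C@@H]2C[C@@H](O)c3c(OCC=C)cc(OCC=C)cc3O2)ccc1OCC=C)CCCC(C)(C)O[Si](CC)(CC)CC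
A6 | alternative 3 | (1R,3S)-1-[2,4-bis(allyloxy)-6-bromophenyl]-3-{4-(allyloxy)-3-[(E)-3,7-dimethyl-7-(triethylsilyloxy)oct-2-en-1-yl]phenyl}propane-1,3-diol | C/C(=C\Cc1cc([C@@H](O)C[C@@H](O)c2c(OCC=C)cc(OCC=C)cc2Br)ccc1OCC=C)CCCC(C)(C)O[Si](CC)(CC)CC
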